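In a one-step world each unit of solid reagent makes one unit of target. Since c_solid reagent lies below c_substrate, solid reagent is the limiting reagent, and target ends at c_solid reagent / c_substrate = 95.0%, the reagent budget: solid reagent charged per substrate charged.

| flask | substrate | solid reagent | capture agent | free catalyst | second catalyst | remark | time |
|---|---|---|---|---|---|---|---|
| north-east | 2 M | 1.9 M | 0.10 M | 5.4 mM | 230 mM | run made earlier |  |
| south | 2 M | 1.9 M | 0.10 M | 5.4 mM | 310 mM | run made earlier |  |
| east | 2 M | 1.9 M | 0.10 M | 5.4 mM | 480 mM | run made earlier |  |
| epsilon | 2.0 M | 1.90 M | 0.100 M | 5.4 mM | 200 mM |  | 30 h |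
| theta | 2.0 M | 1.90 M | 0.100 M | 5.4 mM | 300 mM |  | 30 h |
| alpha | 2.0 M | 1.90 M | 0.100 M | 5.4 mM | 450 mM |  | 30 h |

| run | time / h | target / % |
|---|---|---|
| north-east | 1.50 | 1.4 |
| north-east | 3.00 | 13.2 |
| north-east | 6.00 | 33.4 |
| north-east | 12.0 | 51.9 |
| north-east | 20.0 | 57.6 |
| south | 1.50 | 2.9 |
| south | 3.00 | 15.2 |
| south | 6.00 | 34.8 |
| south | 12.0 | 57.2 |
| south | 20.0 | 60.0 |
| east | 4.00 | 27.3 |
| east | 8.00 | 52.2 |
| east | 12.0 | 58.8 |
| east | 15.0 | 60.3 |
| east | 20.0 | 62.7 |

(each reading ± 1 percentage point)

- solid, in amounts per volume of the solution: solid reagent
- the analysis behind the earlier runs scatters by 1 percentage point, standard deviation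
- at the start none of the solid reagent is in solution

1. which of the two there is more of at the end, epsilon (over-reaction product / target)
2. which of the two there is more of at the end, theta (over-reaction product / target)
3. which of the two there is more of at the end, alpha (over-reaction product / target)
4. final target, as a percentage of the substrate charged, in epsilon
5. final target, as a percentage of the substrate charged, in theta
6. final target, as a percentage of the substrate charged, in alpha

Does the east run reach the budget? No: it stands at 62.7% of target after 20.0 h, 32 percentage points short. The reckoning here takes over-reaction product to be target that has taken up a second unit of reagent, so each unit of it costs two units of budget. Counting the reagent as consumed, over-reaction product is then a correction: budget less target, divided by two.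

Has target stopped before 30 h? The east run gained 25 points between 4.00 h and 8.00 h, but 2.4 points between 15.0 h and 20.0 h, so the last readings are taken as near the end values.

How far does second catalyst move them? From the north-east run to the east run, target at 20.0 h rises by 4.8 points per doubling of c_second catalyst, on readings that scatter by 1 point. Counted from the north-east reading, this gives target of 56.6% in epsilon, whose c_second catalyst lies below the tested range, 59.4% in theta and 62.3% in alpha. The budget then leaves over-reaction product at 19.2%, 17.8% and 16.4%, less than target in epsilon, theta and alpha.

The forecast, holding that “the plateaus should hold”, gave 57%, 60.3% and 63.5% for epsilon, theta and alpha, and named target, target and target as the larger.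

The flasks give target of 56.2%, 59.9% and 62.8%, against over-reaction product of 19.2%, 17.5% and 16.1%.

    substrate + free catalyst ⇌ free catalyst + open intermediate (K = 9.30, k = 28.0 L mol⁻¹ h⁻¹)
    second catalyst + open intermediate ⇌ catalyst intermediate (K = 0.0247 L mol⁻¹, k = 58.0 L mol⁻¹ h⁻¹)
    partner + catalyst intermediate → second catalyst + target (k = 90.9 L mol⁻¹ h⁻¹)
    solid reagent ⇌ partner, rate k4*(cs4 - [partner]) while solid is left; crystals form when [partner] > cs4 (solubility = 1.20 M, k = 0.419 h⁻¹)
    open intermediate + capture agent → trapped intermediate (k = 0.160 L mol⁻¹ h⁻¹)
    partner + target → over-reaction product (k = 0.0649 L mol⁻¹ h⁻¹)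

The budget carries over to a neighbour of alpha charged with 9.20 mM of free catalyst in place of 5.4 mM. Its c_substrate and c_solid reagent are those of alpha, so its budget stays 95.0%. Its target reaches 70.0%, more than the 62.8% of alpha. Budget less that target, divided by two, gives 12.5% of over-reaction product. In that neighbour partner, the dissolved solid reagent, is down to 1.84 × 10⁻⁴ M, and over-reaction product stands at 12.5%.

Readings and results are simulated with made-up constants, and the scatter is random.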